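# Total synthesis of CNP0109452.1 (47) by ring-closing alkyne metathesis at C4–C5

## The problem

Compound 47 is a 19-membered ansa lactam: a fifteen-carbon chain (C1–C15) spans the 1,3-positions (C16 and C20) of a 2,5-dihydroxybenzene ring, joined through the benzylic carbon C15 at one end and the anilide nitrogen at the other. The chain carries seven stereocentres in three groups: C6/C7 (syn methoxy/carbamoyloxy), C10/C11/C12 (10,11-syn, 11,12-anti) and C14/C15 (syn methyl/methoxy). The groups are insulated from one another by the C8=C9 alkene and the C13 methylene, so each needs its own reagent control; only inside the C10–C12 triad can C12 help to set C11 (Felkin sense). Three Z alkenes must be placed, the trisubstituted C8=C9 and the conjugated (2Z,4Z)-dienamide, and the latter isomerises towards E under acid, base, light or reversible conjugate addition. The hydroquinone oxidises in air and cannot be carried unprotected, the primary allylic carbamate at C7 does not tolerate strong base or alkylating agents, and the β-methoxy carbonyl intermediates met on the way epimerise or eliminate easily. The nitrogen on C20 is best carried as a nitro group, which excludes organolithium and Grignard reagents, heterogeneous hydrogenation and dissolving metals until it is unmasked. The feature that opens the key step is the cis C4=C5 bond: it lies in the ring, bears hydrogen on both carbons and is conjugated to C2=C3, so it can be drawn as a ring alkyne C4≡C5. A 19-membered ring holds such an alkyne without strain, and it can be made from two methyl-capped alkynes by a catalyst that ignores the C2=C3 and C8=C9 alkenes.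

## Retrosynthesis

**Hydroquinone.** The last operations cut no skeletal bond: 47 is taken back to quinone 46 and 46 to the arene dimethyl ether 45 (two aryl O–CH3 bonds). Methyl ethers are preferred to acetal or benzyl protection because they come with the cheapest arene source and survive every reagent of the route. The price is a two-step release, and the forward oxidation must act on the ring alone, which its 1,4-dioxygenation ensures.

**Carbamate.** The C7 carbamate C–O bond is cut (45 to alcohol 43), and 43 is traced to silyl ether 42. A primary carbamate would not survive the base and methylating agent of the alkyne stage and could bind the metathesis catalyst; a silyl ether is inert and cannot migrate to the C6 oxygen. The forward carbamoylation has to choose the C7 hydroxyl over the anilide N–H.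

**C4=C5 as an alkyne.** In 42 the cis C4=C5 bond is replaced by a triple bond (41). This keeps the fragile Z,Z-diene out of all earlier intermediates and leaves only one Z alkene in the dienamide region. The forward step is a syn semireduction of a conjugated enyne that must stop at the diene.

**Ring closure.** The C4≡C5 bond of 41 is cut by alkyne metathesis to the open diyne 40, in which C4 and C5 each carry a methyl cap. Closing here is preferred to closing at the amide, which would need a free (2Z)-unsaturated acid on a long chain and acylation of a hindered aniline in the ring-forming step. It is also preferred to closing at C8=C9, a trisubstituted Z alkene that ring-closing olefin metathesis does not deliver reliably. The step forms no stereocentre and touches no alkene; it asks for high dilution and removal of the volatile alkyne by-product.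

**Amide.** Diyne 40 is divided at N–C1 into aniline 34 and acid 38. Acid 38 comes from ester 37, made by Z-selective olefination (C2=C3) of but-2-ynal 36 with phosphonate 20; 36 is the oxidation product of but-2-yn-1-ol 35. An intermolecular acylation with a small, stable acid replaces a macrolactamisation. Aniline 34 holds all seven stereocentres and acid 38 none; the acylation must not isomerise C2=C3.

**C5 alkyne.** Aniline 34 is traced to nitro compound 33, the methyl cap is removed (32), and the alkyne carbon is disconnected from C5 (aldehyde 31, from Weinreb amide 30). Making the alkyne from a C5 carbonyl lets C5 arrive as the acyl carbon of an aldol partner, so no diastereoselective alkynyl addition to a C6 aldehyde is needed. The homologation must not epimerise C6.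

**C6–C7.** Silyl ether 30 and amide 29 lead back to aldol adduct 28, which is cut at C6–C7 into enal 23 and methoxyacetyl imide 25 (from oxazolidinone 24). One aldol step sets both oxygenated centres syn with the C6 methyl ether in place. Dihydroxylation of a C6=C7 alkene would have to distinguish it from C8=C9 and then differentiate two hydroxyls. Enal 23 is smaller by two stereocentres and three carbons.

**C8=C9.** Enal 23 comes from ester 21 through alcohol 22; 21 is cut at C8=C9 into aldehyde 19 and phosphonate 20. A Z-selective phosphonate olefination is the most direct entry to a trisubstituted Z enoate and uses the same reagent as ester 37. The α-stereocentre of 19 must survive, which a kinetic olefination at low temperature allows.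

**C10–C11.** Aldehyde 19 is the ozonolysis product of alkene 17, the methyl ether of homoallylic alcohol 16, which is cut at C10–C11 into aldehyde 14 and a Z-crotyl unit. Crotylboration is preferred to a propionate aldol because the alkene gives the aldehyde in one step. The required 10,11-syn/11,12-anti triad is also the Felkin product from an α-methoxy aldehyde, so reagent and substrate agree.

**C12.** Aldehyde 14 is traced through alcohol 13 and methyl ether 12 to α-hydroxy imide 11, whose C12–O bond is cut to give imide 10. Imide 10 is the hydrogenation product of enoyl imide 9, which is cut at C12=C13 into terminal alkene 6 and acryloyl imide 8 (from oxazolidinone 7). Oxygenating an imide enolate fixes both the position (C12, not C13) and the configuration, which epoxide-opening or dihydroxylation routes next to the C13 methylene would not guarantee. Cross-metathesis attaches the acyl unit without organometallic reagents that the nitro group forbids. This is the longest stretch of the route and is accepted for its reliability.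

**C14–C15 and arene.** Alkene 6 is the methyl ether of alcohol 5, cut at C14–C15 into aldehyde 3 and a Z-crotyl unit. Aldehyde 3 comes from nitrophenol 2 and this from commercial aldehyde 1 by nitration (C20–N). The crotylboration gives the syn pair and the terminal alkene for the cross-metathesis at once; the nitro group is introduced first because the phenol directs it to its only free ortho position.

## Roads not taken

**Alternative 1:** The cut goes through the benzene ring itself (C18–C19, C20–C21 and C16–C21), so arene and macrocycle form together from the open-chain alkenyl(methoxy)carbene pentacarbonylchromium complex A1, whose far end is an N-(4-methoxybenzyl) ynamide. Warming A1 should bring about alkyne insertion, CO insertion and electrocyclisation; after oxidative loss of chromium the phenol A2 results, with C21–OH free and C18–OMe in place.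
- Merits: no nitration, no nitro reduction and no acylation of a hindered aniline. The arene oxygens arrive differentiated, and without a nitro group the chain could be assembled with organometallic couplings in fewer steps than the route to 34.
- Weak points: benzannulation across a 19-membered ring has precedent mainly for simple tethers and competes with oligomerisation. The carbene terminus must be installed by organolithium chemistry on a chain that already holds a (2Z,4Z)-dienamide. That diene is then heated next to a chromium centre that can bind and isomerise it, and the N-benzyl group must still be removed.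
- Comparison: Alternative 1 is better in step economy. Against this, the chosen plan offers a ring closure that forms one bond and no stereocentre, has close precedent for rings of this size, and keeps the Z,Z-diene out of every intermediate before step 29.

**Alternative 2:** The ring is cut at C11–C12, between the two methoxy-bearing carbons, giving the seco dialdehyde A3. Reduction of both formyl groups by SmI2 to ketyl radicals and their coupling would give the macrocyclic diol A4, forming the ring, the C11–C12 bond and both carbinol centres in one step.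
- Merits: it is the most convergent of the four plans. It would replace steps 6–11 (the work spent on C12) and the separate crotylboration for C11.
- Weak points: of four possible diols only the 11R,12S (anti) isomer is wanted, C12 has no neighbouring stereocentre to guide it, and macrocyclic ketyl couplings show no reliable facial bias. The C11 aldehyde of A3 is α-branched and β,γ-unsaturated and should epimerise or move its double bond into conjugation. The reductant can also attack the dienamide, and A4 must then be methylated twice beside a primary carbamate and an anilide N–H.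
- Comparison: in step count Alternative 2 is better. The chosen plan sets against this a secure configuration at C11 and C12, fixed under reagent control before the ring exists.

**Alternative 3:** Here the N–C20 bond is traced back. The lactam A7 (the triethylsilyl analogue of 41) would arise by Beckmann rearrangement of ketoxime A6, made from the 18-membered aryl ketone A5; O-sulfonylation of A6 and migration of aryl carbon C20 from C1 to nitrogen expands the ring by one atom.
- Merits: nitrogen enters last, so no nitro group restricts the reagents of the chain synthesis and no aniline is acylated. The carbocycle A5 could itself be closed by the same alkyne metathesis.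
- Weak points: the rearrangement needs the oxime hydroxyl anti to the arene, that is syn to the branched alkenyl group. Neither oximation of a hindered aryl alkenyl ketone nor the rearrangement conditions guarantee that geometry. Alkenyl migration would give the wrong amide, conjugate addition to the enynone system of A5 and fragmentation are open side paths, and sulfonylation threatens the propargylic and allylic ethers. It needs three operations (ketone, oxime, rearrangement) where the chosen plan needs two (reduction, acylation).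
- Comparison: Alternative 3 is as good at the ring-closing stage and better in reagent freedom. The chosen plan sets against this an amide bond whose regiochemistry cannot go wrong.

Key step: step 28

Assumption (structure): the SMILES is read literally, as the hydroquinone with 2Z,4Z,8Z alkenes and 6S,7S,10S,11R,12S,14S,15R centres; ansa numbering (C1 amide carbonyl, C15 benzylic carbon, C16–C21 arene, nitrogen on C20) is used for the chain throughout.

Assumption (bookkeeping): salts formed by deprotonation (enolates, acetylides, phosphonate anions) and catalyst-bound species count as part of the reagent system and are not numbered; covalent intermediates carried into a second operation are numbered.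

## Route

Step 1
Reactants: 1 2-hydroxy-5-methoxybenzaldehyde
Product: 2 2-hydroxy-5-methoxy-3-nitrobenzaldehyde
Conditions: HNO3 (70%), AcOH, 15 °C to rt
Reagents that add atoms: nitric acid, O[N+](=O)[O-]
Why: Electrophilic aromatic nitration; the phenol directs ortho, its para position is blocked by the methoxy group and C3 is also meta to the formyl group, so one nitro isomer should form.

Step 2
Reactants: 2 2-hydroxy-5-methoxy-3-nitrobenzaldehyde
Product: 3 2,5-dimethoxy-3-nitrobenzaldehyde
Conditions: CH3I, K2CO3, DMF, 50 °C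
Reagents that add atoms: iodomethane, CI
Why: Williamson O-methylation of the acidic ortho-nitrophenol; both ring oxygens are now methyl ethers that last until step 32.

Step 3
Reactants: 3 2,5-dimethoxy-3-nitrobenzaldehyde
Product: 5 (1R,2S)-1-(2,5-dimethoxy-3-nitrophenyl)-2-methylbut-3-en-1-ol, via borinate ester 4 (not isolated)
Conditions: (Z)-but-2-ene, n-BuLi, KOt-Bu, THF, −78 to −45 °C; (+)-Ipc2BOMe [from (−)-α-pinene], then BF3·OEt2, −78 °C; 3, −78 °C; NaOH, H2O2, 0 °C to rt
Reagents that add atoms: (Z)-but-2-ene, C/C=C\C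
Why: Brown crotylboration through a closed chair transition state: the Z-crotyl geometry gives the syn C14/C15 pair and the isopinocampheyl ligands of the (−)-α-pinene series direct attack to the Re face of the aldehyde (15R,14S). The reagent is a neutral borane, so the nitro group is not touched.

Step 4
Reactants: 5 (1R,2S)-1-(2,5-dimethoxy-3-nitrophenyl)-2-methylbut-3-en-1-ol
Product: 6 1-[(1R,2S)-1-methoxy-2-methylbut-3-en-1-yl]-2,5-dimethoxy-3-nitrobenzene
Conditions: NaH, CH3I, THF/DMF, 0 °C to rt
Reagents that add atoms: iodomethane, CI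
Why: Williamson methylation of the benzylic alkoxide; no epimerisable centre is present.

Step 5
Reactants: 7 (S)-4-benzyl-2-oxazolidinone
Product: 8 (S)-3-acryloyl-4-benzyl-2-oxazolidinone
Conditions: acrylic acid, pivaloyl chloride, Et3N, THF, −20 °C; then LiCl, 7, rt
Reagents that add atoms: acrylic acid, C=CC(=O)O
Why: N-acylation of the oxazolidinone through the mixed pivalic anhydride with LiCl/Et3N activation, which avoids the polymerisation seen with acryloyl chloride and strong base.

Step 6
Reactants: 6 1-[(1R,2S)-1-methoxy-2-methylbut-3-en-1-yl]-2,5-dimethoxy-3-nitrobenzene; 8 (S)-3-acryloyl-4-benzyl-2-oxazolidinone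
Product: 9 (S)-4-benzyl-3-[(2E,4S,5R)-5-(2,5-dimethoxy-3-nitrophenyl)-5-methoxy-4-methylpent-2-enoyl]-2-oxazolidinone
Conditions: RuCl2(H2IMes)(=CH-C6H4-2-O-i-Pr) (second-generation Hoveyda–Grubbs catalyst, 5 mol %), 8 (3 equiv), CH2Cl2, 40 °C
Reagents that add atoms: none
Why: Alkene cross-metathesis of a terminal alkene with an electron-poor acryloyl imide used in excess; such pairs give the cross product with E geometry, and the allylic centre C14 is not labilised by the ruthenium carbene.

Step 7
Reactants: 9 (S)-4-benzyl-3-[(2E,4S,5R)-5-(2,5-dimethoxy-3-nitrophenyl)-5-methoxy-4-methylpent-2-enoyl]-2-oxazolidinone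
Product: 10 (S)-4-benzyl-3-[(4S,5R)-5-(2,5-dimethoxy-3-nitrophenyl)-5-methoxy-4-methylpentanoyl]-2-oxazolidinone
Conditions: H2 (1–3 atm), RhCl(PPh3)3 (10 mol %), toluene/EtOH, rt
Reagents that add atoms: none
Why: Homogeneous hydrogenation with RhCl(PPh3)3 saturates the disubstituted C=C and leaves the nitro group, the benzylic ether and the imide untouched.

Step 8
Reactants: 10 (S)-4-benzyl-3-[(4S,5R)-5-(2,5-dimethoxy-3-nitrophenyl)-5-methoxy-4-methylpentanoyl]-2-oxazolidinone
Product: 11 (S)-4-benzyl-3-[(2S,4S,5R)-5-(2,5-dimethoxy-3-nitrophenyl)-2-hydroxy-5-methoxy-4-methylpentanoyl]-2-oxazolidinone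
Conditions: NaN(SiMe3)2, THF, −78 °C; 2-(phenylsulfonyl)-3-phenyloxaziridine, −78 °C; AcOH
Reagents that add atoms: 2-(phenylsulfonyl)-3-phenyloxaziridine, O=S(=O)(c1ccccc1)N1OC1c1ccccc1
Why: Evans enolate oxidation: the chelated Z sodium enolate is hydroxylated by the N-sulfonyloxaziridine on the face opposite the benzyl group, which sets C12 as S. The imide carbonyl fixes the position of oxygenation at C12.

Step 9
Reactants: 11 (S)-4-benzyl-3-[(2S,4S,5R)-5-(2,5-dimethoxy-3-nitrophenyl)-2-hydroxy-5-methoxy-4-methylpentanoyl]-2-oxazolidinone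
Product: 12 (S)-4-benzyl-3-[(2S,4S,5R)-5-(2,5-dimethoxy-3-nitrophenyl)-2,5-dimethoxy-4-methylpentanoyl]-2-oxazolidinone
Conditions: Me3OBF4, 1,8-bis(dimethylamino)naphthalene, 4 Å molecular sieves, CH2Cl2, 0 °C to rt
Reagents that add atoms: trimethyloxonium tetrafluoroborate, C[O+](C)C.F[B-](F)(F)F
Why: O-Methylation with an oxonium salt and a hindered proton scavenger; the non-basic conditions avoid epimerisation and acyl transfer at the α-oxygenated imide.

Step 10
Reactants: 12 (S)-4-benzyl-3-[(2S,4S,5R)-5-(2,5-dimethoxy-3-nitrophenyl)-2,5-dimethoxy-4-methylpentanoyl]-2-oxazolidinone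
Product: 13 (2S,4S,5R)-5-(2,5-dimethoxy-3-nitrophenyl)-2,5-dimethoxy-4-methylpentan-1-ol
Conditions: LiBH4, MeOH (1 equiv), Et2O, 0 °C
Reagents that add atoms: none
Why: Reductive cleavage of the N-acyl oxazolidinone by LiBH4; the nitroarene is inert to borohydride and auxiliary 7 is recovered.

Step 11
Reactants: 13 (2S,4S,5R)-5-(2,5-dimethoxy-3-nitrophenyl)-2,5-dimethoxy-4-methylpentan-1-ol
Product: 14 (2S,4S,5R)-5-(2,5-dimethoxy-3-nitrophenyl)-2,5-dimethoxy-4-methylpentanal
Conditions: Dess–Martin periodinane, NaHCO3, CH2Cl2, 0 °C to rt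
Reagents that add atoms: none
Why: Buffered Dess–Martin oxidation should give the α-methoxy aldehyde without epimerisation; it is used without storage.

Step 12
Reactants: 14 (2S,4S,5R)-5-(2,5-dimethoxy-3-nitrophenyl)-2,5-dimethoxy-4-methylpentanal
Product: 16 (3S,4R,5S,7S,8R)-8-(2,5-dimethoxy-3-nitrophenyl)-5,8-dimethoxy-3,7-dimethyloct-1-en-4-ol, via borinate ester 15 (not isolated)
Conditions: (Z)-but-2-ene, n-BuLi, KOt-Bu, THF, −78 to −45 °C; (+)-Ipc2BOMe [from (−)-α-pinene], then BF3·OEt2, −78 °C; 14, −78 °C; NaOH, H2O2, 0 °C to rt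
Reagents that add atoms: (Z)-but-2-ene, C/C=C\C
Why: Second Brown crotylboration: Z-crotyl gives the 10,11-syn pair and the ligands direct attack to the Re face (11R). This is also the Felkin (11,12-anti) sense preferred by the α-methoxy aldehyde, so reagent and substrate control are matched.

Step 13
Reactants: 16 (3S,4R,5S,7S,8R)-8-(2,5-dimethoxy-3-nitrophenyl)-5,8-dimethoxy-3,7-dimethyloct-1-en-4-ol
Product: 17 1-[(1R,2S,4S,5R,6S)-1,4,5-trimethoxy-2,6-dimethyloct-7-en-1-yl]-2,5-dimethoxy-3-nitrobenzene
Conditions: NaH, CH3I, THF/DMF, 0 °C to rt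
Reagents that add atoms: iodomethane, CI
Why: Williamson methylation of the secondary alkoxide; the C10–C12 triad now carries its final substituents.

Step 14
Reactants: 17 1-[(1R,2S,4S,5R,6S)-1,4,5-trimethoxy-2,6-dimethyloct-7-en-1-yl]-2,5-dimethoxy-3-nitrobenzene
Product: 19 (2R,3R,4S,6S,7R)-7-(2,5-dimethoxy-3-nitrophenyl)-3,4,7-trimethoxy-2,6-dimethylheptanal, via ozonide 18 (not isolated)
Conditions: O3, CH2Cl2, −78 °C (indicator dye end-point); then PPh3, −78 °C to rt
Reagents that add atoms: ozone, [O-][O+]=O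
Why: Ozonolysis of the only alkene with reductive cleavage of the ozonide by PPh3; the nitro-deactivated arene should resist ozone at −78 °C, and the α-branched aldehyde is used at once.

Step 15
Reactants: 19 (2R,3R,4S,6S,7R)-7-(2,5-dimethoxy-3-nitrophenyl)-3,4,7-trimethoxy-2,6-dimethylheptanal; 20 ethyl 2-[bis(2,2,2-trifluoroethoxy)phosphoryl]propanoate
Product: 21 ethyl (2Z,4S,5R,6S,8S,9R)-9-(2,5-dimethoxy-3-nitrophenyl)-5,6,9-trimethoxy-2,4,8-trimethylnon-2-enoate
Conditions: 20, KN(SiMe3)2, 18-crown-6, THF, −78 °C; then 19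
Reagents that add atoms: none
Why: Still–Gennari olefination: the trifluoroethyl phosphonate anion gives the kinetic Z-trisubstituted enoate (C7 and C10 cis), and the low temperature protects the α-stereocentre C10.

Step 16
Reactants: 21 ethyl (2Z,4S,5R,6S,8S,9R)-9-(2,5-dimethoxy-3-nitrophenyl)-5,6,9-trimethoxy-2,4,8-trimethylnon-2-enoate
Product: 22 (2Z,4S,5R,6S,8S,9R)-9-(2,5-dimethoxy-3-nitrophenyl)-5,6,9-trimethoxy-2,4,8-trimethylnon-2-en-1-ol
Conditions: i-Bu2AlH, CH2Cl2, −78 °C
Reagents that add atoms: none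
Why: 1,2-Reduction of the enoate to the allylic alcohol with retention of alkene geometry; at −78 °C the nitro group is not reduced.

Step 17
Reactants: 22 (2Z,4S,5R,6S,8S,9R)-9-(2,5-dimethoxy-3-nitrophenyl)-5,6,9-trimethoxy-2,4,8-trimethylnon-2-en-1-ol
Product: 23 (2Z,4S,5R,6S,8S,9R)-9-(2,5-dimethoxy-3-nitrophenyl)-5,6,9-trimethoxy-2,4,8-trimethylnon-2-enal
Conditions: Dess–Martin periodinane, NaHCO3, CH2Cl2, 0 °C
Reagents that add atoms: none
Why: Buffered Dess–Martin oxidation of the allylic alcohol; the Z-enal is used at once to limit Z-to-E isomerisation.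

Step 18
Reactants: 24 (R)-4-benzyl-2-oxazolidinone
Product: 25 (R)-4-benzyl-3-(2-methoxyacetyl)-2-oxazolidinone
Conditions: n-BuLi, THF, −78 °C; methoxyacetyl chloride, −78 to 0 °C
Reagents that add atoms: methoxyacetyl chloride, COCC(=O)Cl
Why: N-acylation of the lithiated oxazolidinone with an acid chloride, the standard entry to glycolate imides.

Step 19
Reactants: 23 (2Z,4S,5R,6S,8S,9R)-9-(2,5-dimethoxy-3-nitrophenyl)-5,6,9-trimethoxy-2,4,8-trimethylnon-2-enal; 25 (R)-4-benzyl-3-(2-methoxyacetyl)-2-oxazolidinone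
Product: 28 (R)-4-benzyl-3-[(2R,3S,4Z,6S,7R,8S,10S,11R)-11-(2,5-dimethoxy-3-nitrophenyl)-3-hydroxy-2,7,8,11-tetramethoxy-4,6,10-trimethylundec-4-enoyl]-2-oxazolidinone, via boron enolate 26 (not isolated), via boron aldolate 27 (not isolated)
Conditions: 25, Bu2BOTf, Et3N, CH2Cl2, −78 to 0 °C; 23, −78 to 0 °C; pH 7 buffer, MeOH, H2O2, 0 °C
Reagents that add atoms: none
Why: Evans syn glycolate aldol: the Z boron enolate adds through a chair transition state on the face opposite the benzyl group, giving the 6,7-syn pair (6S,7S in the target) with the C6 methoxy group already in place. Auxiliary control should override the remote centres of 23.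

Step 20
Reactants: 28 (R)-4-benzyl-3-[(2R,3S,4Z,6S,7R,8S,10S,11R)-11-(2,5-dimethoxy-3-nitrophenyl)-3-hydroxy-2,7,8,11-tetramethoxy-4,6,10-trimethylundec-4-enoyl]-2-oxazolidinone
Product: 29 (2R,3S,4Z,6S,7R,8S,10S,11R)-11-(2,5-dimethoxy-3-nitrophenyl)-3-hydroxy-N,2,7,8,11-pentamethoxy-N,4,6,10-tetramethylundec-4-enamide
Conditions: MeONHMe·HCl, AlMe3, THF, −20 to 0 °C
Reagents that add atoms: N,O-dimethylhydroxylamine hydrochloride, CNOC.Cl
Why: Aluminium amide transamination to the Weinreb amide, assisted by the free β-hydroxyl; auxiliary 24 is recovered.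

Step 21
Reactants: 29 (2R,3S,4Z,6S,7R,8S,10S,11R)-11-(2,5-dimethoxy-3-nitrophenyl)-3-hydroxy-N,2,7,8,11-pentamethoxy-N,4,6,10-tetramethylundec-4-enamide
Product: 30 3-O-(tert-butyldimethylsilyl) ether of 29
Conditions: t-BuMe2SiOTf, 2,6-lutidine, CH2Cl2, −78 to 0 °C
Reagents that add atoms: tert-butyldimethylsilyl trifluoromethanesulfonate, CC(C)(C)[Si](C)(C)OS(=O)(=O)C(F)(F)F
Why: Silylation of the hindered allylic alcohol with the silyl triflate; the silyl ether protects C7 through the base-mediated steps and the metathesis.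

Step 22
Reactants: 30 3-O-(tert-butyldimethylsilyl) ether of 29
Product: 32 tert-butyl{[(3S,4S,5Z,7S,8R,9S,11S,12R)-12-(2,5-dimethoxy-3-nitrophenyl)-3,8,9,12-tetramethoxy-5,7,11-trimethyldodec-5-en-1-yn-4-yl]oxy}dimethylsilane, via aldehyde 31 (not isolated)
Conditions: i-Bu2AlH, THF, −78 °C; then MeOH, K2CO3, dimethyl (1-diazo-2-oxopropyl)phosphonate, −78 °C to rt
Reagents that add atoms: dimethyl (1-diazo-2-oxopropyl)phosphonate, COP(=O)(OC)C(=[N+]=[N-])C(C)=O
Why: Reduction of the Weinreb amide stops at the chelated hemiaminal, which releases aldehyde 31 on adding methanol. Ohira–Bestmann homologation then gives the terminal alkyne, and the mild carbonate base should leave the existing C6 centre intact.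

Step 23
Reactants: 32 tert-butyl{[(3S,4S,5Z,7S,8R,9S,11S,12R)-12-(2,5-dimethoxy-3-nitrophenyl)-3,8,9,12-tetramethoxy-5,7,11-trimethyldodec-5-en-1-yn-4-yl]oxy}dimethylsilane
Product: 33 tert-butyl{[(4S,5S,6Z,8S,9R,10S,12S,13R)-13-(2,5-dimethoxy-3-nitrophenyl)-4,9,10,13-tetramethoxy-6,8,12-trimethyltridec-6-en-2-yn-5-yl]oxy}dimethylsilane
Conditions: LiN(SiMe3)2, THF, −78 °C; CH3OTf, −78 to −40 °C
Reagents that add atoms: methyl trifluoromethanesulfonate, COS(=O)(=O)C(F)(F)F
Why: Deprotonation of the terminal alkyne and C-methylation of the acetylide with methyl triflate at low temperature give the methyl-capped alkyne that the metathesis needs.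

Step 24
Reactants: 33 tert-butyl{[(4S,5S,6Z,8S,9R,10S,12S,13R)-13-(2,5-dimethoxy-3-nitrophenyl)-4,9,10,13-tetramethoxy-6,8,12-trimethyltridec-6-en-2-yn-5-yl]oxy}dimethylsilane
Product: 34 3-[(1R,2S,4S,5R,6S,7Z,9S,10S)-9-(tert-butyldimethylsilyloxy)-1,4,5,10-tetramethoxy-2,6,8-trimethyltridec-7-en-11-yn-1-yl]-2,5-dimethoxyaniline
Conditions: Zn dust, AcOH, THF, 0 °C to rt
Reagents that add atoms: none
Why: Electron-transfer reduction of the nitro group by zinc in acetic acid gives the aniline; the isolated alkyne, the trisubstituted alkene and the silyl ether are not affected.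

Step 25
Reactants: 35 but-2-yn-1-ol; 20 ethyl 2-[bis(2,2,2-trifluoroethoxy)phosphoryl]propanoate
Product: 37 ethyl (2Z)-2-methylhex-2-en-4-ynoate, via but-2-ynal 36 (not isolated)
Conditions: MnO2, CH2Cl2, rt, filter; the solution added to 20, KN(SiMe3)2, 18-crown-6, THF, −78 °C
Reagents that add atoms: none
Why: Propargylic oxidation with MnO2 gives the volatile ynal 36, which is olefinated in solution by Still–Gennari olefination to the Z-enynoate (ester and alkynyl group cis).

Step 26
Reactants: 37 ethyl (2Z)-2-methylhex-2-en-4-ynoate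
Product: 38 (2Z)-2-methylhex-2-en-4-ynoic acid
Conditions: LiOH, THF/H2O, 0 °C to rt; then aq. HCl to pH 3
Reagents that add atoms: lithium hydroxide, [Li+].[OH-]
Why: Saponification under mild conditions; the Z geometry is kinetically stable to hydroxide at this temperature.

Step 27
Reactants: 34 3-[(1R,2S,4S,5R,6S,7Z,9S,10S)-9-(tert-butyldimethylsilyloxy)-1,4,5,10-tetramethoxy-2,6,8-trimethyltridec-7-en-11-yn-1-yl]-2,5-dimethoxyaniline; 38 (2Z)-2-methylhex-2-en-4-ynoic acid
Product: 40 (2Z)-N-{3-[(1R,2S,4S,5R,6S,7Z,9S,10S)-9-(tert-butyldimethylsilyloxy)-1,4,5,10-tetramethoxy-2,6,8-trimethyltridec-7-en-11-yn-1-yl]-2,5-dimethoxyphenyl}-2-methylhex-2-en-4-ynamide (seco diyne anilide), via acid chloride 39 (not isolated)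
Conditions: 38, 1-chloro-N,N,2-trimethylprop-1-en-1-amine, CH2Cl2, 0 °C; then 34, pyridine, 0 °C to rt
Reagents that add atoms: none
Why: The acid chloride is formed under neutral conditions with the α-chloroenamine and acylates the hindered, electron-rich aniline. No nucleophilic catalyst is present that could isomerise C2=C3 by conjugate addition.

Step 28
Reactants: 40 seco diyne anilide
Product: 41 19-membered (2Z,8Z)-en-4-yne lactam (C7 O-TBS, arene dimethyl ether; 6S,7S,10S,11R,12S,14S,15R)
Conditions: Mo(≡CC6H4OMe-4)(OSiPh3)3 (15 mol %), 5 Å molecular sieves, toluene (0.002 M), rt to 80 °C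
Reagents that add atoms: none
Why: Ring-closing alkyne metathesis: the molybdenum alkylidyne adds to a methyl-capped alkyne of 40 in a [2+2] step to a metallacyclobutadiene, which opens to a substrate-bound alkylidyne; an intramolecular [2+2]/cycloreversion with the second alkyne forms C4≡C5 and releases Mo≡CCH3, which carries the chain. The closest known reaction type is ring-closing alkyne metathesis of diynes to macrocyclic 1,3-enynes with triarylsilanolate molybdenum alkylidynes. The 19-membered ring is closed by joining the two alkyne termini (a metathesis macrocyclisation with both reacting carbons sp-hybridised); the linear C3–C4≡C5–C6 unit fits a ring of this size without strain, and adsorption of but-2-yne on the 5 Å sieves drives the closure. No stereocentre is formed. Selectivity for alkyne over alkene is inherent to the alkylidyne, so C2=C3 and C8=C9 keep their Z geometry; ring over oligomer is secured by high dilution and by reversibility, which returns oligomers to the ring. The electron-richer C5 alkyne should load the catalyst first and the conjugated alkyne close the ring, and the silanolate ligands should tolerate the ethers, the silyl ether and the anilide N–H, which is hydrogen-bonded to the ortho methoxy group.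

Step 29
Reactants: 41 19-membered (2Z,8Z)-en-4-yne lactam
Product: 42 19-membered (2Z,4Z,8Z)-triene lactam (C7 O-TBS, arene dimethyl ether)
Conditions: Zn (activated with Cu(OAc)2 and AgNO3), MeOH/H2O/THF, rt to 40 °C
Reagents that add atoms: none
Why: Boland semireduction: the activated zinc transfers electrons only to the conjugated alkyne and protonation gives the cis alkene. Isolated alkenes are not reduced and the reaction should stop at the diene.

Step 30
Reactants: 42 19-membered (2Z,4Z,8Z)-triene lactam (C7 O-TBS)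
Product: 43 C7 alcohol of 42
Conditions: HF·pyridine, pyridine, THF, 0 °C to rt
Reagents that add atoms: none
Why: Fluoride-mediated desilylation under buffered conditions, to which the Z,Z-dienamide and the methyl ethers are stable.

Step 31
Reactants: 43 C7 alcohol of 42
Product: 45 C7 carbamate (arene dimethyl ether of 47), via trichloroacetyl carbamate 44 (not isolated)
Conditions: Cl3CC(O)NCO, CH2Cl2, 0 °C; then K2CO3, MeOH, rt
Reagents that add atoms: trichloroacetyl isocyanate, O=C=NC(=O)C(Cl)(Cl)Cl
Why: Addition of the C7 alcohol to the acyl isocyanate gives N-acyl carbamate 44, and mild methanolysis removes the trichloroacetyl group. The anilide N–H is too weak a nucleophile to compete.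

Step 32
Reactants: 45 C7 carbamate (arene dimethyl ether)
Product: 46 quinone (C18 and C21 carbonyls)
Conditions: (NH4)2Ce(NO3)6, CH3CN/H2O, 0 °C
Reagents that add atoms: water, O
Why: Oxidative demethylation of the para-dimethoxyarene by tetravalent cerium: two one-electron oxidations, addition of water at the ipso carbons and loss of methanol give the para-quinone. The diene and the carbamate are much harder to oxidise than the arene.

Step 33
Reactants: 46 quinone
Product: 47 CNP0109452.1 (hydroquinone)
Conditions: Na2S2O4, EtOAc/H2O, rt, argon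
Reagents that add atoms: none
Why: Two-electron reduction of the quinone by dithionite gives the hydroquinone; nothing else in 46 is reducible under these conditions, and air is excluded during isolation.

## Compound list

1 | 2-hydroxy-5-methoxybenzaldehyde | COc1ccc(O)c(C=O)c1 | starting material
2 | 2-hydroxy-5-methoxy-3-nitrobenzaldehyde | O=Cc1cc(OC)cc([N+](=O)[O-])c1O | intermediate
3 | 2,5-dimethoxy-3-nitrobenzaldehyde | O=Cc1cc(OC)cc([N+](=O)[O-])c1OC | intermediate
4 | O-bis(isopinocampheyl)boryl derivative (borinate ester) of 5, (−)-α-pinene series | C=C[C@H](C)[C@@H](OB([C@H]1C[C@H]2C[C@@H]([C@@H]1C)C2(C)C)[C@H]1C[C@H]2C[C@@H]([C@@H]1C)C2(C)C)c1cc(OC)cc(c1OC)[N+](=O)[O-] | intermediate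
5 | (1R,2S)-1-(2,5-dimethoxy-3-nitrophenyl)-2-methylbut-3-en-1-ol | C=C[C@H](C)[C@@H](O)c1cc(OC)cc(c1OC)[N+](=O)[O-] | intermediate
6 | 1-[(1R,2S)-1-methoxy-2-methylbut-3-en-1-yl]-2,5-dimethoxy-3-nitrobenzene | C=C[C@H](C)[C@@H](OC)c1cc(OC)cc(c1OC)[N+](=O)[O-] | intermediate
7 | (S)-4-benzyl-2-oxazolidinone | O=C1N[C@@H](Cc2ccccc2)CO1 | starting material
8 | (S)-3-acryloyl-4-benzyl-2-oxazolidinone | C=CC(=O)N1[C@@H](Cc2ccccc2)COC1=O | intermediate
9 | (S)-4-benzyl-3-[(2E,4S,5R)-5-(2,5-dimethoxy-3-nitrophenyl)-5-methoxy-4-methylpent-2-enoyl]-2-oxazolidinone | O=C(/C=C/[C@H](C)[C@@H](OC)c1cc(OC)cc(c1OC)[N+](=O)[O-])N1[C@@H](Cc2ccccc2)COC1=O | intermediate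
10 | (S)-4-benzyl-3-[(4S,5R)-5-(2,5-dimethoxy-3-nitrophenyl)-5-methoxy-4-methylpentanoyl]-2-oxazolidinone | O=C(CC[C@H](C)[C@@H](OC)c1cc(OC)cc(c1OC)[N+](=O)[O-])N1[C@@H](Cc2ccccc2)COC1=O | intermediate
11 | (S)-4-benzyl-3-[(2S,4S,5R)-5-(2,5-dimethoxy-3-nitrophenyl)-2-hydroxy-5-methoxy-4-methylpentanoyl]-2-oxazolidinone | O=C([C@@H](O)C[C@H](C)[C@@H](OC)c1cc(OC)cc(c1OC)[N+](=O)[O-])N1[C@@H](Cc2ccccc2)COC1=O | intermediate
12 | (S)-4-benzyl-3-[(2S,4S,5R)-5-(2,5-dimethoxy-3-nitrophenyl)-2,5-dimethoxy-4-methylpentanoyl]-2-oxazolidinone | O=C([C@@H](OC)C[C@H](C)[C@@H](OC)c1cc(OC)cc(c1OC)[N+](=O)[O-])N1[C@@H](Cc2ccccc2)COC1=O | intermediate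
13 | (2S,4S,5R)-5-(2,5-dimethoxy-3-nitrophenyl)-2,5-dimethoxy-4-methylpentan-1-ol | OC[C@@H](OC)C[C@H](C)[C@@H](OC)c1cc(OC)cc(c1OC)[N+](=O)[O-] | intermediate
14 | (2S,4S,5R)-5-(2,5-dimethoxy-3-nitrophenyl)-2,5-dimethoxy-4-methylpentanal | O=C[C@@H](OC)C[C@H](C)[C@@H](OC)c1cc(OC)cc(c1OC)[N+](=O)[O-] | intermediate
15 | O-bis(isopinocampheyl)boryl derivative (borinate ester) of 16, (−)-α-pinene series | C=C[C@H](C)[C@@H](OB([C@H]1C[C@H]2C[C@@H]([C@@H]1C)C2(C)C)[C@H]1C[C@H]2C[C@@H]([C@@H]1C)C2(C)C)[C@@H](OC)C[C@H](C)[C@@H](OC)c1cc(OC)cc(c1OC)[N+](=O)[O-] | intermediate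
16 | (3S,4R,5S,7S,8R)-8-(2,5-dimethoxy-3-nitrophenyl)-5,8-dimethoxy-3,7-dimethyloct-1-en-4-ol | C=C[C@H](C)[C@@H](O)[C@@H](OC)C[C@H](C)[C@@H](OC)c1cc(OC)cc(c1OC)[N+](=O)[O-] | intermediate
17 | 1-[(1R,2S,4S,5R,6S)-1,4,5-trimethoxy-2,6-dimethyloct-7-en-1-yl]-2,5-dimethoxy-3-nitrobenzene | C=C[C@H](C)[C@@H](OC)[C@@H](OC)C[C@H](C)[C@@H](OC)c1cc(OC)cc(c1OC)[N+](=O)[O-] | intermediate
18 | ozonide (1,2,4-trioxolane) of 17, both epimers at the ring carbon | C1(OCOO1)[C@H](C)[C@@H](OC)[C@@H](OC)C[C@H](C)[C@@H](OC)c2cc(OC)cc(c2OC)[N+](=O)[O-] | intermediate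
19 | (2R,3R,4S,6S,7R)-7-(2,5-dimethoxy-3-nitrophenyl)-3,4,7-trimethoxy-2,6-dimethylheptanal | O=C[C@H](C)[C@@H](OC)[C@@H](OC)C[C@H](C)[C@@H](OC)c1cc(OC)cc(c1OC)[N+](=O)[O-] | intermediate
20 | ethyl 2-[bis(2,2,2-trifluoroethoxy)phosphoryl]propanoate | CCOC(=O)C(C)P(=O)(OCC(F)(F)F)OCC(F)(F)F | starting material
21 | ethyl (2Z,4S,5R,6S,8S,9R)-9-(2,5-dimethoxy-3-nitrophenyl)-5,6,9-trimethoxy-2,4,8-trimethylnon-2-enoate | CCOC(=O)/C(C)=C\[C@H](C)[C@@H](OC)[C@@H](OC)C[C@H](C)[C@@H](OC)c1cc(OC)cc(c1OC)[N+](=O)[O-] | intermediate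
22 | (2Z,4S,5R,6S,8S,9R)-9-(2,5-dimethoxy-3-nitrophenyl)-5,6,9-trimethoxy-2,4,8-trimethylnon-2-en-1-ol | OC/C(C)=C\[C@H](C)[C@@H](OC)[C@@H](OC)C[C@H](C)[C@@H](OC)c1cc(OC)cc(c1OC)[N+](=O)[O-] | intermediate
23 | (2Z,4S,5R,6S,8S,9R)-9-(2,5-dimethoxy-3-nitrophenyl)-5,6,9-trimethoxy-2,4,8-trimethylnon-2-enal | O=C/C(C)=C\[C@H](C)[C@@H](OC)[C@@H](OC)C[C@H](C)[C@@H](OC)c1cc(OC)cc(c1OC)[N+](=O)[O-] | intermediate
24 | (R)-4-benzyl-2-oxazolidinone | O=C1N[C@H](Cc2ccccc2)CO1 | starting material
25 | (R)-4-benzyl-3-(2-methoxyacetyl)-2-oxazolidinone | COCC(=O)N1[C@H](Cc2ccccc2)COC1=O | intermediate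
26 | (Z)-dibutylboron enolate of 25 | CO/C=C(\OB(CCCC)CCCC)N1[C@H](Cc2ccccc2)COC1=O | intermediate
27 | O-dibutylboryl aldolate of 28 | O=C([C@H](OC)[C@@H](OB(CCCC)CCCC)/C(C)=C\[C@H](C)[C@@H](OC)[C@@H](OC)C[C@H](C)[C@@H](OC)c1cc(OC)cc(c1OC)[N+](=O)[O-])N1[C@H](Cc2ccccc2)COC1=O | intermediate
28 | (R)-4-benzyl-3-[(2R,3S,4Z,6S,7R,8S,10S,11R)-11-(2,5-dimethoxy-3-nitrophenyl)-3-hydroxy-2,7,8,11-tetramethoxy-4,6,10-trimethylundec-4-enoyl]-2-oxazolidinone | O=C([C@H](OC)[C@@H](O)/C(C)=C\[C@H](C)[C@@H](OC)[C@@H](OC)C[C@H](C)[C@@H](OC)c1cc(OC)cc(c1OC)[N+](=O)[O-])N1[C@H](Cc2ccccc2)COC1=O | intermediate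
29 | (2R,3S,4Z,6S,7R,8S,10S,11R)-11-(2,5-dimethoxy-3-nitrophenyl)-3-hydroxy-N,2,7,8,11-pentamethoxy-N,4,6,10-tetramethylundec-4-enamide | CON(C)C(=O)[C@H](OC)[C@@H](O)/C(C)=C\[C@H](C)[C@@H](OC)[C@@H](OC)C[C@H](C)[C@@H](OC)c1cc(OC)cc(c1OC)[N+](=O)[O-] | intermediate
30 | (2R,3S,4Z,6S,7R,8S,10S,11R)-3-(tert-butyldimethylsilyloxy)-11-(2,5-dimethoxy-3-nitrophenyl)-N,2,7,8,11-pentamethoxy-N,4,6,10-tetramethylundec-4-enamide | CON(C)C(=O)[C@H](OC)[C@@H](O[Si](C)(C)C(C)(C)C)/C(C)=C\[C@H](C)[C@@H](OC)[C@@H](OC)C[C@H](C)[C@@H](OC)c1cc(OC)cc(c1OC)[N+](=O)[O-] | intermediate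
31 | (2R,3S,4Z,6S,7R,8S,10S,11R)-3-(tert-butyldimethylsilyloxy)-11-(2,5-dimethoxy-3-nitrophenyl)-2,7,8,11-tetramethoxy-4,6,10-trimethylundec-4-enal | O=C[C@H](OC)[C@@H](O[Si](C)(C)C(C)(C)C)/C(C)=C\[C@H](C)[C@@H](OC)[C@@H](OC)C[C@H](C)[C@@H](OC)c1cc(OC)cc(c1OC)[N+](=O)[O-] | intermediate
32 | tert-butyl{[(3S,4S,5Z,7S,8R,9S,11S,12R)-12-(2,5-dimethoxy-3-nitrophenyl)-3,8,9,12-tetramethoxy-5,7,11-trimethyldodec-5-en-1-yn-4-yl]oxy}dimethylsilane | C#C[C@H](OC)[C@@H](O[Si](C)(C)C(C)(C)C)/C(C)=C\[C@H](C)[C@@H](OC)[C@@H](OC)C[C@H](C)[C@@H](OC)c1cc(OC)cc(c1OC)[N+](=O)[O-] | intermediate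
33 | tert-butyl{[(4S,5S,6Z,8S,9R,10S,12S,13R)-13-(2,5-dimethoxy-3-nitrophenyl)-4,9,10,13-tetramethoxy-6,8,12-trimethyltridec-6-en-2-yn-5-yl]oxy}dimethylsilane | CC#C[C@H](OC)[C@@H](O[Si](C)(C)C(C)(C)C)/C(C)=C\[C@H](C)[C@@H](OC)[C@@H](OC)C[C@H](C)[C@@H](OC)c1cc(OC)cc(c1OC)[N+](=O)[O-] | intermediate
34 | 3-[(1R,2S,4S,5R,6S,7Z,9S,10S)-9-(tert-butyldimethylsilyloxy)-1,4,5,10-tetramethoxy-2,6,8-trimethyltridec-7-en-11-yn-1-yl]-2,5-dimethoxyaniline | CC#C[C@H](OC)[C@@H](O[Si](C)(C)C(C)(C)C)/C(C)=C\[C@H](C)[C@@H](OC)[C@@H](OC)C[C@H](C)[C@@H](OC)c1cc(OC)cc(c1OC)N | intermediate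
35 | but-2-yn-1-ol | CC#CCO | starting material
36 | but-2-ynal | CC#CC=O | intermediate
37 | ethyl (2Z)-2-methylhex-2-en-4-ynoate | CCOC(=O)/C(C)=C\C#CC | intermediate
38 | (2Z)-2-methylhex-2-en-4-ynoic acid | OC(=O)/C(C)=C\C#CC | intermediate
39 | (2Z)-2-methylhex-2-en-4-ynoyl chloride | ClC(=O)/C(C)=C\C#CC | intermediate
40 | seco diyne anilide: (2Z)-N-{3-[(1R,2S,4S,5R,6S,7Z,9S,10S)-9-(tert-butyldimethylsilyloxy)-1,4,5,10-tetramethoxy-2,6,8-trimethyltridec-7-en-11-yn-1-yl]-2,5-dimethoxyphenyl}-2-methylhex-2-en-4-ynamide | CC#C[C@H](OC)[C@@H](O[Si](C)(C)C(C)(C)C)/C(C)=C\[C@H](C)[C@@H](OC)[C@@H](OC)C[C@H](C)[C@@H](OC)c1cc(OC)cc(c1OC)NC(=O)/C(C)=C\C#CC | intermediate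
41 | 19-membered (2Z,8Z)-en-4-yne lactam; 6S,7S,10S,11R,12S,14S,15R; 7-O-TBS; 6,11,12,15-tetramethoxy; 2,8,10,14-tetramethyl; arene 18,21-dimethyl ether | CO[C@H]1[C@@H](OC)C[C@H](C)[C@@H](OC)c2cc(OC)cc(c2OC)NC(=O)/C(C)=C\C#C[C@H](OC)[C@@H](O[Si](C)(C)C(C)(C)C)/C(C)=C\[C@@H]1C | intermediate
42 | 19-membered (2Z,4Z,8Z)-triene lactam; otherwise as 41 | CO[C@H]1[C@@H](OC)C[C@H](C)[C@@H](OC)c2cc(OC)cc(c2OC)NC(=O)/C(C)=C\C=C/[C@H](OC)[C@@H](O[Si](C)(C)C(C)(C)C)/C(C)=C\[C@@H]1C | intermediate
43 | C7 alcohol of 42 (7S-hydroxy; arene dimethyl ether) | CO[C@H]1[C@@H](OC)C[C@H](C)[C@@H](OC)c2cc(OC)cc(c2OC)NC(=O)/C(C)=C\C=C/[C@H](OC)[C@@H](O)/C(C)=C\[C@@H]1C | intermediate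
44 | C7 N-(trichloroacetyl)carbamate of 43 | CO[C@H]1[C@@H](OC)C[C@H](C)[C@@H](OC)c2cc(OC)cc(c2OC)NC(=O)/C(C)=C\C=C/[C@H](OC)[C@@H](OC(=O)NC(=O)C(Cl)(Cl)Cl)/C(C)=C\[C@@H]1C | intermediate
45 | C7 carbamate, arene 18,21-dimethyl ether of 47 | CO[C@H]1[C@@H](OC)C[C@H](C)[C@@H](OC)c2cc(OC)cc(c2OC)NC(=O)/C(C)=C\C=C/[C@H](OC)[C@@H](OC(N)=O)/C(C)=C\[C@@H]1C | intermediate
46 | quinone of 47 (C18 and C21 carbonyls) | CO[C@H]1[C@@H](OC)C[C@H](C)[C@@H](OC)C2=CC(=O)C=C(C2=O)NC(=O)/C(C)=C\C=C/[C@H](OC)[C@@H](OC(N)=O)/C(C)=C\[C@@H]1C | intermediate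
47 | CNP0109452.1: 19-membered (2Z,4Z,8Z) ansa lactam hydroquinone, 6S,7S,10S,11R,12S,14S,15R, 7-carbamate | CO[C@H]1[C@@H](OC)C[C@H](C)[C@@H](OC)c2cc(O)cc(c2O)NC(=O)/C(C)=C\C=C/[C@H](OC)[C@@H](OC(N)=O)/C(C)=C\[C@@H]1C | target

## Step count and least certain steps

Total step count: 33. Longest linear sequence: 29 steps from 1 (steps 1–4, 6–17, 19–24 and 27–33); steps 5, 18, 25 and 26 make the side components 8, 25 and 38.

**Step 28 (key step).** The most likely failure is oligomerisation by intermolecular metathesis. The catalyst may also stall, because the conjugated, electron-poor alkyne engages the alkylidyne slowly while the anilide and the ether oxygens compete for molybdenum. The fallback closes the ring by amide formation, with the C4≡C5 alkyne in place beforehand. It sets out from 32: the lithium acetylide (LiN(SiMe3)2, THF, −78 °C) is formylated with DMF to the ynal F1. Still–Gennari olefination with 20 gives the ethyl (2Z)-en-4-ynoate F2, Zn/AcOH reduces the nitro group to the amino ester F3, and LiOH hydrolysis gives the amino acid F4. Macrolactamisation of F4 with bis(2-oxo-3-oxazolidinyl)phosphinic chloride and i-Pr2NEt in toluene at high dilution returns to the route at 41.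

**Step 29.** The risks are reduction beyond the diene, incomplete conversion in the strained conjugated system, or Z-to-E isomerisation through reversible electron transfer to the dienamide. The fallback replaces electron transfer by syn-hydrosilylation and protodesilylation. From 41, BnMe2SiH and Pt2[(CH2=CHSiMe2)2O]3 in THF should add H and Si cis across the alkyne (silicon at C4) to give the alkenylsilane F5. Bu4NF in THF then removes the alkenyl silyl group with retention and the C7 silyl ether at the same time, returning to the route at 43.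

**Step 23.** The acetylide or the amide base may transfer an electron to, or add to, the nitroarene faster than C-methylation takes place. The fallback avoids a carbanion altogether. From 32, N-bromosuccinimide with catalytic AgNO3 in acetone gives the 1-bromoalkyne F6, and Negishi coupling with MeZnCl and Pd(PPh3)4 in THF returns to the route at 33.

**Step 3.** With the electron-poor, ortho-substituted aldehyde the facial selectivity of the crotylboration may be incomplete, and the antipode would be carried into later steps as diastereomers that are hard to remove. The fallback uses auxiliary control. From 3, an Evans syn aldol with (R)-4-benzyl-3-propionyl-2-oxazolidinone (Bu2BOTf, Et3N) gives the aldol adduct F7. Transamination (MeONHMe·HCl, AlMe3) gives the Weinreb amide F8, O-methylation (Me3OBF4, 1,8-bis(dimethylamino)naphthalene) gives the methyl ether F9, and i-Bu2AlH gives the aldehyde F10. Wittig methylenation (Ph3P=CH2) returns to the route at 6.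

## Further compounds

F1 | step 28 | (4S,5S,6Z,8S,9R,10S,12S,13R)-5-(tert-butyldimethylsilyloxy)-13-(2,5-dimethoxy-3-nitrophenyl)-4,9,10,13-tetramethoxy-6,8,12-trimethyltridec-6-en-2-ynal | O=CC#C[C@H](OC)[C@@H](O[Si](C)(C)C(C)(C)C)/C(C)=C\[C@H](C)[C@@H](OC)[C@@H](OC)C[C@H](C)[C@@H](OC)c1cc(OC)cc(c1OC)[N+](=O)[O-]
F2 | step 28 | ethyl (2Z)-en-4-ynoate of the nitro seco chain (C1–C15, 7-O-TBS) | CCOC(=O)/C(C)=C\C#C[C@H](OC)[C@@H](O[Si](C)(C)C(C)(C)C)/C(C)=C\[C@H](C)[C@@H](OC)[C@@H](OC)C[C@H](C)[C@@H](OC)c1cc(OC)cc(c1OC)[N+](=O)[O-]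
F3 | step 28 | amino ester (aniline) corresponding to F2 | CCOC(=O)/C(C)=C\C#C[C@H](OC)[C@@H](O[Si](C)(C)C(C)(C)C)/C(C)=C\[C@H](C)[C@@H](OC)[C@@H](OC)C[C@H](C)[C@@H](OC)c1cc(OC)cc(c1OC)N
F4 | step 28 | seco amino acid (2Z)-en-4-ynoic acid | OC(=O)/C(C)=C\C#C[C@H](OC)[C@@H](O[Si](C)(C)C(C)(C)C)/C(C)=C\[C@H](C)[C@@H](OC)[C@@H](OC)C[C@H](C)[C@@H](OC)c1cc(OC)cc(c1OC)N
F5 | step 29 | 4-(benzyldimethylsilyl) derivative of 42 (C3 and C6 cis on C4=C5) | CO[C@H]1[C@@H](OC)C[C@H](C)[C@@H](OC)c2cc(OC)cc(c2OC)NC(=O)/C(C)=C\C([Si](C)(C)Cc3ccccc3)=C/[C@H](OC)[C@@H](O[Si](C)(C)C(C)(C)C)/C(C)=C\[C@@H]1C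
F6 | step 23 | 1-bromoalkyne from 32 | BrC#C[C@H](OC)[C@@H](O[Si](C)(C)C(C)(C)C)/C(C)=C\[C@H](C)[C@@H](OC)[C@@H](OC)C[C@H](C)[C@@H](OC)c1cc(OC)cc(c1OC)[N+](=O)[O-]
F7 | step 3 | (R)-4-benzyl-3-[(2R,3R)-3-(2,5-dimethoxy-3-nitrophenyl)-3-hydroxy-2-methylpropanoyl]-2-oxazolidinone | O=C([C@H](C)[C@@H](O)c1cc(OC)cc(c1OC)[N+](=O)[O-])N1[C@H](Cc2ccccc2)COC1=O
F8 | step 3 | (2R,3R)-3-(2,5-dimethoxy-3-nitrophenyl)-3-hydroxy-N-methoxy-N,2-dimethylpropanamide | CON(C)C(=O)[C@H](C)[C@@H](O)c1cc(OC)cc(c1OC)[N+](=O)[O-]
F9 | step 3 | (2R,3R)-3-(2,5-dimethoxy-3-nitrophenyl)-N,3-dimethoxy-N,2-dimethylpropanamide | CON(C)C(=O)[C@H](C)[C@@H](OC)c1cc(OC)cc(c1OC)[N+](=O)[O-]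
F10 | step 3 | (2R,3R)-3-(2,5-dimethoxy-3-nitrophenyl)-3-methoxy-2-methylpropanal | O=C[C@H](C)[C@@H](OC)c1cc(OC)cc(c1OC)[N+](=O)[O-]
A1 | alternative 1 | open-chain alkenyl(methoxy)carbene pentacarbonylchromium complex with terminal N-(4-methoxybenzyl) ynamide | C#CN(Cc1ccc(OC)cc1)C(=O)/C(C)=C\C=C/[C@H](OC)[C@@H](O[Si](C)(C)C(C)(C)C)/C(C)=C\[C@H](C)[C@@H](OC)[C@@H](OC)C[C@H](C)[C@@H](OC)/C=C/C(OC)=[Cr](=C=O)(=C=O)(=C=O)(=C=O)=C=O
A2 | alternative 1 | ansa 4-methoxyphenol N-(4-methoxybenzyl) lactam (C7 O-TBS) | CO[C@H]1[C@@H](OC)C[C@H](C)[C@@H](OC)c2cc(OC)cc(c2O)N(Cc3ccc(OC)cc3)C(=O)/C(C)=C\C=C/[C@H](OC)[C@@H](O[Si](C)(C)C(C)(C)C)/C(C)=C\[C@@H]1C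
A3 | alternative 2 | seco dialdehyde (C11 and C12 formyl groups) | O=CC[C@H](C)[C@@H](OC)c1cc(OC)cc(c1OC)NC(=O)/C(C)=C\C=C/[C@H](OC)[C@@H](OC(N)=O)/C(C)=C\[C@H](C)C=O
A4 | alternative 2 | macrocyclic 11,12-diol | O[C@H]1[C@@H](O)C[C@H](C)[C@@H](OC)c2cc(OC)cc(c2OC)NC(=O)/C(C)=C\C=C/[C@H](OC)[C@@H](OC(N)=O)/C(C)=C\[C@@H]1C
A5 | alternative 3 | 18-membered aryl (2Z)-en-4-ynyl ketone (C7 O-TES) | CO[C@H]1[C@@H](OC)C[C@H](C)[C@@H](OC)c2cc(OC)cc(c2OC)C(=O)/C(C)=C\C#C[C@H](OC)[C@@H](O[Si](CC)(CC)CC)/C(C)=C\[C@@H]1C
A6 | alternative 3 | ketoxime of A5, hydroxyl anti to the arene | CO[C@H]1[C@@H](OC)C[C@H](C)[C@@H](OC)c2cc(OC)cc(c2OC)/C(=N/O)/C(C)=C\C#C[C@H](OC)[C@@H](O[Si](CC)(CC)CC)/C(C)=C\[C@@H]1C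
A7 | alternative 3 | 19-membered (2Z)-en-4-yne lactam (C7 O-TES) | CO[C@H]1[C@@H](OC)C[C@H](C)[C@@H](OC)c2cc(OC)cc(c2OC)NC(=O)/C(C)=C\C#C[C@H](OC)[C@@H](O[Si](CC)(CC)CC)/C(C)=C\[C@@H]1C
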